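Interpolated, the spring run needs 5.22 h to make the 36.0 % of target that the midnight run has after 4.00 h. Keep that delay.

| setting | spring | midnight | flask |
|---|---|---|---|
| substrate | 28 mM | 28 mM | 28 mM |
| precatalyst | 2.8 µM | 4.2 µM | 2.8 µM |
| remark | the very flask that is asked about, followed so far | run made earlier |  |

| run | time / h | target / % |
|---|---|---|
| spring | 0.667 | 1.1 |
| spring | 2.00 | 11.2 |
| spring | 4.00 | 27.1 |
| spring | 5.00 | 34.8 |
| spring | 8.00 | 51.2 |
| spring | 10.0 | 56.0 |
| midnight | 0.833 | 1.6 |
| midnight | 1.33 | 6.5 |
| midnight | 2.00 | 11.5 |
| midnight | 4.00 | 36.0 |
| midnight | 6.00 | 52.4 |
| midnight | 10.0 | 64.4 |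

(standard deviation of a reading: 1 percentage point)

- factor on the rate of making target when 50 % of the substrate are converted if precatalyst is charged twice over
- factor on the rate when 50 % of the substrate are converted if precatalyst is charged at 0.60 µM instead

- the numbers in the tables scatter by 1 percentage point (one standard deviation)

Your first guess may be a rate proportional to the charged [precatalyst]. Then the charge ratio of 1.50 would stretch the clock by the same factor. But the readings give a stretch of 1.30. If the two curves are one curve on stretched clocks, slopes at equal target differ by that stretch. So define the loading exponent, the logarithm of the stretch over the logarithm of the charge ratio: 0.656.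

Is a value below one plausible? In the spring run, target grows by a factor of 10.2 while time grows by 3.00, which looks like the square of time. Activity growing with charge and time would then give an exponent of 0.5. This is rough, since the first reading is 1.1 % with a scatter of 1 percentage point.

A second objection: the stretch belongs to equal target, and the question concerns equal conversion. If the last midnight reading, 64.4 %, is near the final target, half conversion lies near 32.2 % of target, not far below the pair used. So I keep the exponent. It gives 1.58 for a charge of 5.60 µM and 0.364 for 0.60 µM.

The forecast differs from my reckoning: 2.1 and 0.19, on the ground of “near-first-order behaviour”.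

    precatalyst → enzyme (k = 2.40 × 10⁻⁴ min⁻¹)
    substrate + enzyme → target + enzyme, rate k2*[substrate]^2*[enzyme]/(1 + ([substrate]/Kh2)^2) (22.0 mM, k = 31000 M⁻² s⁻¹)
    substrate → uncatalysed product (k = 0.00110 min⁻¹)

This flask gives 1.53 for a charge of 5.60 µM, a loading exponent of 0.614, against my 0.656. The 0.60 µM flask gives 0.346, an exponent of 0.690. In this flask the precatalyst turned into enzyme, which was 3.54 % of the catalyst at 2.50 h and 16.5 % at 12.5 h, while substrate went to target and to uncatalysed product, with 1.5 % of it left at 25.0 h. Half of its substrate was converted after 4.20 h, with target forming at 2.56 mM h⁻¹. In the 0.60 µM flask, at that same conversion, 90.5 % of the catalyst was still precatalyst.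

Readings and results come from a simulation on assumed constants; scatter was added.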